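**Retrosynthetic overview**
1. Militarinone A (19) ⇐ desilylation ⇐ aldol-type condensation (C2'=C3' of the side chain) between acetyl N-hydroxypyridone 10 and dienal 17.
2. Key disconnection, a C–O bond: the C2–O bond of the cyclic hydroxamic acid. 10 ⇐ 2-chloropyridine 6 by percarboxylate SNAr and an in-flask [3,3] O-to-N oxygen shift (new); the 4-OH is unveiled in the same flask.
3. 6 ⇐ C3 lithiation/acetylation of 4 ⇐ aryl-magnesium from 1 + ketone 2; this addition fixes the cis relationship of the two cyclohexane oxygens.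
4. 17 ⇐ two Wittig homologations ⇐ (2R,4R)-2,4-dimethylhexan-1-ol 14 ⇐ catalyst-controlled double hydrogenation of dienol 13 (from tiglic aldehyde 11), which sets both methyl stereocentres.
5. Rings: none is built. The pyridine and cyclohexane rings are bought, and the pyridine is turned into the 1-hydroxy-2-pyridone in step 3.

Assumption: the target is taken as the SMILES gives it, (8R,10R) in the side chain with the two cyclohexane hydroxyls cis; in step 6 the ligand antipode that gives the (2R,4R) alcohol is used, fixed in a test run by optical rotation.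

**Route**

Step 1
Reactants: 1 5-bromo-2-chloro-4-methoxypyridine; 2 4-(tert-butyldimethylsilyloxy)cyclohexanone
Product: 4 4-(tert-butyldimethylsilyloxy)-1-(6-chloro-4-methoxypyridin-3-yl)cyclohexan-1-ol (OH cis to OTBS), via pyridylmagnesium chloride 3 (not isolated)
Conditions: iPrMgCl·LiCl, THF, −15 °C; then LaCl3·2LiCl, 2, −15 → 0 °C; aq. NH4Cl
Reagents that add atoms: none
Why: Br/Mg exchange and 1,2-addition of the aryl-magnesium to the ketone (LaCl3·2LiCl suppresses enolisation); the bulky ortho-substituted aryl group enters equatorially on the chair with equatorial OTBS, giving the axial OH cis to OTBS, and the minor epimer is removed by chromatography.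

Step 2
Reactants: 4 4-(tert-butyldimethylsilyloxy)-1-(6-chloro-4-methoxypyridin-3-yl)cyclohexan-1-ol
Product: 6 1-{5-[cis-4-(tert-butyldimethylsilyloxy)-1-hydroxycyclohexyl]-2-chloro-4-methoxypyridin-3-yl}ethan-1-one, via dilithiated pyridine 5 (not isolated)
Conditions: LiN(iPr)2 (2.3 equiv), THF, −78 °C; then MeC(O)N(OMe)Me, −78 → −40 °C; aq. NH4Cl
Reagents that add atoms: N-methoxy-N-methylacetamide, CC(=O)N(C)OC
Why: Directed ortho-lithiation at the ring C–H flanked by Cl and OMe (the first equivalent of base takes the OH proton) followed by Weinreb ketone synthesis; no stereocentre is touched.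

Step 3
Reactants: 6 1-{5-[cis-4-(tert-butyldimethylsilyloxy)-1-hydroxycyclohexyl]-2-chloro-4-methoxypyridin-3-yl}ethan-1-one
Product: 10 3-acetyl-5-[cis-4-(tert-butyldimethylsilyloxy)-1-hydroxycyclohexyl]-1,4-dihydroxypyridin-2(1H)-one, via 2-pyridyl perester 7 (not isolated), via N-aroyloxy-2-pyridone 8 (not isolated), via 4-methoxy-1-hydroxy-2-pyridone 9 (not isolated)
Conditions: m-CPBA (1.5 equiv), K2CO3 (3 equiv), DMF, 0 → 40 °C; then LiOH, H2O, 60 °C; Na2S2O3, then HCl to pH 4
Reagents that add atoms: 3-chloroperoxybenzoic acid, OOC(=O)c1cccc(Cl)c1; lithium hydroxide, [Li+].[OH-]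
Why: Proposed new method: the α-effect nucleophile ArCO3K displaces chloride at C2 (SNAr, activated by the ring nitrogen and the ortho acetyl group) to give perester 7, whose weak O–O bond is placed for a [3,3] shift across N1=C2–O–O–C=O that forms the N–O bond and the pyridone carbonyl (8), after which hydroxide cleaves the N–O ester (9) and hydrolyses the doubly activated 4-methoxy vinylogous ester by addition–elimination (10); the closest known reaction types are hydroxide SNAr on 2-chloropyridine N-oxides to give 1-hydroxy-2-pyridones, SNAr of peroxide anions on chloro-azines, and the [3,3] rearrangement of aryl peresters in the ortho-acyloxylation of phenols with diacyl peroxides.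

Step 4
Reactants: 11 (E)-2-methylbut-2-enal
Product: 12 ethyl (2E,4E)-2,4-dimethylhexa-2,4-dienoate
Conditions: Ph3P=C(Me)CO2Et, CH2Cl2, 40 °C
Reagents that add atoms: ethyl 2-(triphenylphosphoranylidene)propanoate, CCOC(=O)C(C)=P(c1ccccc1)(c1ccccc1)c1ccccc1
Why: Wittig olefination with a stabilised ylide gives the E-trisubstituted alkene.

Step 5
Reactants: 12 ethyl (2E,4E)-2,4-dimethylhexa-2,4-dienoate
Product: 13 (2E,4E)-2,4-dimethylhexa-2,4-dien-1-ol
Conditions: iBu2AlH (2.2 equiv), CH2Cl2, −78 → 0 °C; aq. KNaC4H4O6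
Reagents that add atoms: none
Why: 1,2-reduction of the conjugated ester to the allylic alcohol with the aluminium hydride, without conjugate reduction.

Step 6
Reactants: 13 (2E,4E)-2,4-dimethylhexa-2,4-dien-1-ol
Product: 14 (2R,4R)-2,4-dimethylhexan-1-ol
Conditions: H2 (50 bar), [Ir(cod)(L)]BArF (1 mol %; L = 1-(2,6-diisopropylphenyl)-3-{[2-(1-adamantyl)-4,5-dihydrooxazol-4-yl]methyl}imidazol-2-ylidene, BArF = B[3,5-(CF3)2C6H3]4), CH2Cl2, 25 °C
Reagents that add atoms: none
Why: Iridium-catalysed asymmetric hydrogenation of trisubstituted alkenes (N-heterocyclic carbene–oxazoline catalyst of the kind used on 2,4-dimethyl dienols); both E-alkenes show the catalyst the same substitution pattern, so addition to the same enantioface at each gives the syn (2R,4R) dyad.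

Step 7
Reactants: 14 (2R,4R)-2,4-dimethylhexan-1-ol
Product: 16 (2E,4R,6R)-2,4,6-trimethyloct-2-enal, via (2R,4R)-2,4-dimethylhexanal 15 (not isolated)
Conditions: (COCl)2, DMSO, Et3N, CH2Cl2, −78 → 0 °C; then Ph3P=C(Me)CHO, toluene, 90 °C
Reagents that add atoms: 2-(triphenylphosphoranylidene)propanal, CC(C=O)=P(c1ccccc1)(c1ccccc1)c1ccccc1
Why: Swern oxidation and immediate Wittig olefination with the stabilised formyl ylide give the E-enal; using the aldehyde crude and at once avoids epimerisation of its α-stereocentre.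

Step 8
Reactants: 16 (2E,4R,6R)-2,4,6-trimethyloct-2-enal
Product: 17 (2E,4E,6R,8R)-4,6,8-trimethyldeca-2,4-dienal
Conditions: Ph3P=CHCHO (0.95 equiv), toluene, 80 °C
Reagents that add atoms: (triphenylphosphoranylidene)acetaldehyde, O=CC=P(c1ccccc1)(c1ccccc1)c1ccccc1
Why: Wittig two-carbon homologation with the stabilised formylmethylene ylide gives the E-alkene; a slight deficit of ylide limits further homologation.

Step 9
Reactants: 10 3-acetyl-5-[cis-4-(tert-butyldimethylsilyloxy)-1-hydroxycyclohexyl]-1,4-dihydroxypyridin-2(1H)-one; 17 (2E,4E,6R,8R)-4,6,8-trimethyldeca-2,4-dienal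
Product: 18 5-[cis-4-(tert-butyldimethylsilyloxy)-1-hydroxycyclohexyl]-1,4-dihydroxy-3-[(2E,4E,6E,8R,10R)-6,8,10-trimethyldodeca-2,4,6-trienoyl]pyridin-2(1H)-one
Conditions: piperidine (1.5 equiv), EtOH, 4 Å MS, 60 °C
Reagents that add atoms: none
Why: Amine-mediated aldol (Claisen–Schmidt) condensation of the 3-acetyl-4-hydroxypyridone with the dienal via its iminium ion, with E1cB loss of water to the conjugated E-alkene; no stereocentre is touched.

Step 10
Reactants: 18 5-[cis-4-(tert-butyldimethylsilyloxy)-1-hydroxycyclohexyl]-1,4-dihydroxy-3-[(2E,4E,6E,8R,10R)-6,8,10-trimethyldodeca-2,4,6-trienoyl]pyridin-2(1H)-one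
Product: 19 militarinone A
Conditions: HF·pyridine, pyridine, THF, 0 → 25 °C
Reagents that add atoms: none
Why: Fluoride-mediated desilylation under buffered conditions that spare the acid-labile tertiary carbinol and the triene; no stereocentre is touched.

**Compound list**
1 | 5-bromo-2-chloro-4-methoxypyridine | COc1cc(Cl)ncc1Br | starting material
2 | 4-(tert-butyldimethylsilyloxy)cyclohexanone | O=C1CCC(O[Si](C)(C)C(C)(C)C)CC1 | starting material
3 | (6-chloro-4-methoxypyridin-3-yl)magnesium chloride (LiCl complex, not isolated) | COc1cc(Cl)ncc1[Mg]Cl | intermediate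
4 | 4-(tert-butyldimethylsilyloxy)-1-(6-chloro-4-methoxypyridin-3-yl)cyclohexan-1-ol, OH cis to OTBS | COc1cc(Cl)ncc1[C@]2(O)CC[C@@H](O[Si](C)(C)C(C)(C)C)CC2 | intermediate
5 | lithium alkoxide of 4 lithiated at the ring carbon between Cl and OMe (not isolated) | COc1c([Li])c(Cl)ncc1[C@]2(O[Li])CC[C@@H](O[Si](C)(C)C(C)(C)C)CC2 | intermediate
6 | 1-{5-[cis-4-(tert-butyldimethylsilyloxy)-1-hydroxycyclohexyl]-2-chloro-4-methoxypyridin-3-yl}ethan-1-one | COc1c(C(C)=O)c(Cl)ncc1[C@]2(O)CC[C@@H](O[Si](C)(C)C(C)(C)C)CC2 | intermediate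
7 | OO-{3-acetyl-5-[cis-4-(tert-butyldimethylsilyloxy)-1-hydroxycyclohexyl]-4-methoxypyridin-2-yl} 3-chlorobenzenecarboperoxoate (not isolated) | COc1c(C(C)=O)c(OOC(=O)c3cccc(Cl)c3)ncc1[C@]2(O)CC[C@@H](O[Si](C)(C)C(C)(C)C)CC2 | intermediate
8 | 3-acetyl-5-[cis-4-(tert-butyldimethylsilyloxy)-1-hydroxycyclohexyl]-4-methoxy-2-oxopyridin-1(2H)-yl 3-chlorobenzoate (not isolated) | COc1c(C(C)=O)c(=O)n(OC(=O)c3cccc(Cl)c3)cc1[C@]2(O)CC[C@@H](O[Si](C)(C)C(C)(C)C)CC2 | intermediate
9 | 3-acetyl-5-[cis-4-(tert-butyldimethylsilyloxy)-1-hydroxycyclohexyl]-1-hydroxy-4-methoxypyridin-2(1H)-one (not isolated) | COc1c(C(C)=O)c(=O)n(O)cc1[C@]2(O)CC[C@@H](O[Si](C)(C)C(C)(C)C)CC2 | intermediate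
10 | 3-acetyl-5-[cis-4-(tert-butyldimethylsilyloxy)-1-hydroxycyclohexyl]-1,4-dihydroxypyridin-2(1H)-one | CC(=O)c1c(O)c([C@]2(O)CC[C@@H](O[Si](C)(C)C(C)(C)C)CC2)cn(O)c1=O | intermediate
11 | (E)-2-methylbut-2-enal (tiglic aldehyde) | C/C=C(\C)C=O | starting material
12 | ethyl (2E,4E)-2,4-dimethylhexa-2,4-dienoate | C/C=C(\C)/C=C(\C)C(=O)OCC | intermediate
13 | (2E,4E)-2,4-dimethylhexa-2,4-dien-1-ol | C/C=C(\C)/C=C(\C)CO | intermediate
14 | (2R,4R)-2,4-dimethylhexan-1-ol | CC[C@@H](C)C[C@@H](C)CO | intermediate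
15 | (2R,4R)-2,4-dimethylhexanal (not isolated) | CC[C@@H](C)C[C@@H](C)C=O | intermediate
16 | (2E,4R,6R)-2,4,6-trimethyloct-2-enal | CC[C@@H](C)C[C@@H](C)/C=C(\C)C=O | intermediate
17 | (2E,4E,6R,8R)-4,6,8-trimethyldeca-2,4-dienal | CC[C@@H](C)C[C@@H](C)/C=C(C)/C=C/C=O | intermediate
18 | 5-[cis-4-(tert-butyldimethylsilyloxy)-1-hydroxycyclohexyl]-1,4-dihydroxy-3-[(2E,4E,6E,8R,10R)-6,8,10-trimethyldodeca-2,4,6-trienoyl]pyridin-2(1H)-one | CC[C@@H](C)C[C@@H](C)/C=C(C)/C=C/C=C/C(=O)c1c(O)c([C@]2(O)CC[C@@H](O[Si](C)(C)C(C)(C)C)CC2)cn(O)c1=O | intermediate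
19 | militarinone A, 5-(cis-1,4-dihydroxycyclohexyl)-1,4-dihydroxy-3-[(2E,4E,6E,8R,10R)-6,8,10-trimethyldodeca-2,4,6-trienoyl]pyridin-2(1H)-one | CC[C@@H](C)C[C@@H](C)/C=C(C)/C=C/C=C/C(=O)c1c(O)c([C@]2(O)CC[C@@H](O)CC2)cn(O)c1=O | target

**Step count**
Total: 10 steps. Longest linear sequence: 7 steps (steps 4, 5, 6, 7, 8, 9, 10).

**Three steps most likely to fail, each with a fallback**

Step 3 (the proposed new step). The percarboxylate may be too weak a nucleophile for the 4-methoxy-substituted ring. The perester may be cleaved at its acyl carbon before it rearranges, which would give the N–H pyridone. The acetyl group may suffer Baeyer–Villiger oxidation. The fallback uses known chemistry and sets out from 6. N-oxidation with m-CPBA in ClCH2CH2Cl at 60 °C gives 3-acetyl-5-[cis-4-(tert-butyldimethylsilyloxy)-1-hydroxycyclohexyl]-2-chloro-4-methoxypyridine 1-oxide F1. Aqueous LiOH in THF at 50 °C then displaces chloride at C2 (SNAr on a 2-chloropyridine N-oxide, which gives the 1-hydroxy-2-pyridone directly) and hydrolyses the 4-methoxy group. This returns to the route at 10, at the cost of one extra step.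

Step 9. In 10 the acetyl group is part of a vinylogous acid and three OH groups are acidic, so the condensation with an aliphatic dienal may be slow or low-yielding, or the product may close by oxa-Michael addition of the 4-OH. The fallback sets out from 9, which is isolated by stopping step 3 after cleavage of the N–O ester with LiOH at 0 °C. In 9 the acetyl group is an ordinary aryl methyl ketone. Claisen–Schmidt condensation with 17 (KOH, EtOH/H2O, 25 °C) gives 5-[cis-4-(tert-butyldimethylsilyloxy)-1-hydroxycyclohexyl]-1-hydroxy-4-methoxy-3-[(2E,4E,6E,8R,10R)-6,8,10-trimethyldodeca-2,4,6-trienoyl]pyridin-2(1H)-one F2. LiOH in THF/H2O at 50 °C then hydrolyses the 4-methoxy group, now activated further by the trienoyl group, and the route is rejoined at 18.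

Step 8. The product 17 is a less hindered aldehyde than the α-branched enal 16, so a second homologation to the trienal and some Z-isomer can lower the yield. The fallback sets out from 16. Horner–Wadsworth–Emmons reaction with (EtO)2P(O)CH2CO2Et and NaH in THF gives ethyl (2E,4E,6R,8R)-4,6,8-trimethyldeca-2,4-dienoate F3. Reduction with iBu2AlH gives (2E,4E,6R,8R)-4,6,8-trimethyldeca-2,4-dien-1-ol F4. Oxidation of this allylic alcohol with MnO2 in CH2Cl2 returns to the route at 17.

Further compounds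
F1 | step 3 | 3-acetyl-5-[cis-4-(tert-butyldimethylsilyloxy)-1-hydroxycyclohexyl]-2-chloro-4-methoxypyridine 1-oxide | COc1c(C(C)=O)c(Cl)[n+]([O-])cc1[C@]2(O)CC[C@@H](O[Si](C)(C)C(C)(C)C)CC2
F2 | step 9 | 5-[cis-4-(tert-butyldimethylsilyloxy)-1-hydroxycyclohexyl]-1-hydroxy-4-methoxy-3-[(2E,4E,6E,8R,10R)-6,8,10-trimethyldodeca-2,4,6-trienoyl]pyridin-2(1H)-one | CC[C@@H](C)C[C@@H](C)/C=C(C)/C=C/C=C/C(=O)c1c(OC)c([C@]2(O)CC[C@@H](O[Si](C)(C)C(C)(C)C)CC2)cn(O)c1=O
F3 | step 8 | ethyl (2E,4E,6R,8R)-4,6,8-trimethyldeca-2,4-dienoate | CC[C@@H](C)C[C@@H](C)/C=C(C)/C=C/C(=O)OCC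
F4 | step 8 | (2E,4E,6R,8R)-4,6,8-trimethyldeca-2,4-dien-1-ol | CC[C@@H](C)C[C@@H](C)/C=C(C)/C=C/CO
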